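The rate constants come from no measurement; the flask was simulated.

L forms when one E.D meets one D.G, so follow the supply of each.

    E + D → E.D (k1 = 1.5 L mol⁻¹ s⁻¹)
    D + G → D.G (k2 = 24 L mol⁻¹ s⁻¹)
    E.D + D.G → L (k3 = 210 L mol⁻¹ s⁻¹)
    2 E.D → E.D2 (k4 = 78 L mol⁻¹ s⁻¹)
    E + D.G → E.D.G (k5 = 7.1 L mol⁻¹ s⁻¹)

in all of them: E 13 mM

|  | G | D | time | remark |
|---|---|---|---|---|
| eta | 1.10 equiv | 4.00 equiv (fed, over 20.0 s) | 25 s | a stirred flask in which D is dosed at a steady rate over 20.0 s without added volume, worked up at 25 s |
| alpha | 1.10 equiv | 4.00 equiv | 25 s | everything together in a closed stirred flask, run for 25 s |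
| zeta | 1.10 equiv (fed, over 20.0 s) | 4.00 equiv | 25 s | all but G at the start; G goes in evenly over 20.0 s, the run ends at 25 s |
| beta | 1.10 equiv | 4.00 equiv |  | one stirred flow tank at steady state, fed with the mixture as stated, mean residence time 25 s |

- percentages count the E that a species holds: one E.D2 counts as two
- a doubled species enters its step squared and goes two at a time
- the stated concentrations are those of everything mixed, before any reaction; amounts are the same in each set-up
- the feed brings no volume worth counting
- run time (eta): 25 s

1. order of the set-ups by the amount of L at the outlet or at the end, in percent of the E put in, highest first (eta / alpha / zeta / beta)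
2. amount of L at the outlet or at the end, in percent of the E put in, eta
3. amount of L at the outlet or at the end, in percent of the E put in, alpha
4. amount of L at the outlet or at the end, in percent of the E put in, zeta
5. amount of L at the outlet or at the end, in percent of the E put in, beta

**G balance.** Write the balance of G, the reagent charged in the smaller amount: 1.10 equiv against 4.00 equiv of D. G leaves into D.G, and D.G leaves into L or E.D.G. Now compare zeta with eta, which hold the same charges but feed different reagents.

**Zeta reckoned.** Start with zeta. In zeta, G enters a flask of D, and its half-life against charged D is 0.555 s, shorter than the 20.0 s feed. So take D.G as made at the feed rate of G. Take E.D as made at its constant times charged E and charged D. Divide the first rate into the second to get 1.42. Call this the pairing ratio, E.D made per D.G made at the start.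

**Eta reckoned.** In eta, E and G share the incoming D. The ratio is therefore 0.0568, lower than in zeta. Eta makes D.G in surplus. In alpha, D.G has a half-life of 7.5 s against charged E, shorter than the 25 s run. So expect eta to pass D.G into E.D.G. Zeta stands above one, so expect some E.D to double into E.D2. Commit to an order: L higher in zeta than in eta. The ratio gives no percentages.

**The forecast.** The forecast gives 16% for eta, 44% for alpha, 50% for zeta and 38% for beta, in the order zeta > alpha > beta > eta. Its ground for eta is that “the early D.G diverts E into E.D.G”.

**The result.** The flasks give 28.2% for eta, 45.2% for alpha, 48.9% for zeta and 37.2% for beta, in the order zeta > alpha > beta > eta. Eta stands 12 percentage points above the forecast; the other three fall within the margin. At 25.0 s, eta, with ratio 0.0568, holds 50.9% as E.D.G and 0.514% as E.D2. Zeta, with ratio 1.42, holds 17.7% and 19.2%.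

**Less G.** Take the neighbour of zeta charged with 0.660 equiv of G. Its pairing ratio is 2.36, higher than zeta's, so expect a larger E.D surplus. The neighbour ends with 30.8% as E.D2, more than the 19.2% of zeta. Its E.D.G stands at 9.02%, and its L at 41.5%.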